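The numbers in the tables stem from a simulated flask on assumed constants; scatter was added.

Start with G.

common to all: G 0.979 M; Z 0.178 M

| flask | L | temperature | remark | time |
|---|---|---|---|---|
| eta | 0.89 M | 5 °C | the very flask that is asked about, followed so far |  |
| beta | 0.60 M | 11 °C | run made earlier |  |
| flask | 0.89 M | 5 °C |  | 30 h |
- oak: at 30 h raise the temperature by 15 K, then wait 15 h
- elm: change nothing and wait 15 h more
- birch: at 30 h take out 90% of the D then present, then wait 15 h
- D, in percent of the L first charged, at 30 h
- which option adds most D ("none" when 2 percentage points or less is all one gets) (oak / elm / birch / none)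
- D present, with what was taken out counted in, in percent of the L first charged, after oak
- D present, with what was taken out counted in, in percent of the L first charged, after birch
- removed D is counted in
- the numbers in the tables scatter by 1 percentage point (one standard deviation)
- candidate steps: J -> D; G + Z -> Q; D <-> E; L + G -> J; L <-> X
eta run (percent of the L charged)

| time / h | D / % | L / % |
|---|---|---|
| 5.00 | 34.1 | 3.3 |
| 10.0 | 33.5 | 2.0 |
| 15.0 | 34.8 | 3.1 |
| 20.0 | 34.5 | 4.8 |

beta run (percent of the L charged)

| time / min | D / % | L / % |
|---|---|---|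
| 15.0 | 40.9 | 2.3 |
| 40.0 | 48.9 | 0.9 |
| 80.0 | 46.8 | 0 |
| 120 | 46.8 | 1.3 |

(scatter of a reading: 1 percentage point)

I read the tables down their D columns. In eta, D runs 34.1%, 33.5%, 34.8%, 34.5%, flat within a scatter of 1 percentage point, with L at 3.3% by the first reading. In beta, D stays near 48.9%, 46.8%, 46.8% from 40.0 min on, and L is again low. So I took D to be in balance with E, and asked how much material reached that pair.

If Z takes its whole charge of G, eta gives 90.0%; this is the reach, the G not spent on Z divided by the L charged. It is below one, so G is the limiting reagent in eta. Beta has G to spare, with a reach of 134%, so I counted its pair as the whole charge.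

The mean D in eta, 34.2%, is then a D share of 38.0% of the pair at 5 °C. The late beta readings give a share of 47.5% at 11 °C. As ratios of E to D these are 1.63 and 1.11.

Carrying that fall on, in logarithm and in proportion to the temperature, over the 15 K of oak gives a ratio of 0.617. With the reach unchanged, I expected 55.6% of D after oak. For birch I kept the D taken out and let the rest of the pair rebalance, which gives 53.3%. Elm gains nothing on a balanced pair, so I chose oak, with D at 34.2% at 30 h.

The forecast said 34.5%, oak, 54.5% after oak and 53.6% after birch, and called it close: “Oak and birch are nearly tied”. My oak figure stood higher than its figure.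

The flask gave 34.7% of D at 30 h, 56.8% after oak and 54.0% after birch, while elm added 0 points.

    J → D (k = 6.70 × 10⁻⁴ s⁻¹, Ea = 79.0 kJ mol⁻¹)
    G + Z → Q (k = 0.00490 M⁻¹ s⁻¹, Ea = 50.0 kJ mol⁻¹)
    D ⇌ E (K = 1.60, k = 4.60 × 10⁻⁴ s⁻¹, Ea = 79.0 kJ mol⁻¹, ΔH = −45.0 kJ mol⁻¹)
    L + G → J (k = 0.00470 M⁻¹ s⁻¹, Ea = 68.0 kJ mol⁻¹)
    L ⇌ X (K = 2.80, k = 1.70 × 10⁻⁴ s⁻¹, Ea = 88.0 kJ mol⁻¹, ΔH = −64.0 kJ mol⁻¹)
    (constants at 5 °C)

In the flask the forward half-life of D turning into E is 0.42 h, shorter than the 30 h waited, and D plus E stands at 90.3% at 30.0 h, against a reach of 90.0%. In the neighbour flask with 0.59 M of G, Z keeps 41% of its charge, so I counted the 0.105 M of Q actually formed: the reach becomes 54.5%, which with the share 38.0% gives 20.7% of D, and that neighbour flask holds 21.0%.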